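## The problem

Target 31 is a single cyclohexane ring in which every carbon except C2 is a stereocentre. C1 carries the side chain, C3 and C4 carry the epoxide (methyl on C4), and C5 and C6 carry two angelate esters that are trans to each other. A sixth stereocentre, C8 (S), lies on the chain C7(=C14H2)–C8(OAc)–CH2–CH=CMe2.

Apart from the epoxide there is no ring fusion to transmit configuration, so it must be passed from centre to centre. C5 can come from the chiral pool, C6 and C1 from an auxiliary-controlled aldol addition to a C5 aldehyde, and C1 can then govern C3 and C4. C8 is insulated from the ring by the sp2 carbon C7 and needs reagent control.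

The fragile parts are:
- the trisubstituted epoxide with its tertiary C4–O bond (acid);
- the two (Z)-2-methylbut-2-enoates (base, nucleophiles and heat turn them into tiglates);
- the allylic acetate;
- the two side-chain olefins, which would compete with C3=C4 in any epoxidation.

The epoxide must therefore be in place before the side chain is built, and the esters must come last, with O8 distinguished from O5 and O6.

The feature that carries the plan is that the epoxide oxygen at C4 and carbon C7 at C1 lie on the same ring face in a 1,4 relation. If C7 is a carboxyl group, its oxygen can span the ring in a boat and bond to C4 on that face only.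

## Retrosynthesis

**Ester C–O bonds at O5 and O6.** Target 31 is opened to diol 28 and angelic acid 29. The angelates go on last because nothing after them may be basic or hot for long. Diol 28 comes from bis-silyl ether 27, and 27 from allylic alcohol 26 by acetylation. Putting the acetate on O8 while O5 and O6 are still silylated is what distinguishes the two kinds of ester.

**C7–C8 bond.** Alcohol 26 is cut into 2-iodoalkene 23 and 4-methylpent-3-enal 25 (from alcohol 24). Cutting C8–C9 would need a prenyl nucleophile to react at its α-carbon, and cutting C1–C7 would need an sp3–sp2 coupling at a crowded ring carbon. The C7–C8 cut makes the 1,1-disubstituted olefin and the carbinol in one Nozaki–Hiyama–Kishi step, with C8 set by a chiral ligand. The forward reaction must tolerate an epoxide and silyl ethers.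

**C7–I and C7–C14.** Iodide 23 comes from terminal alkyne 21 by Markovnikov hydroalumination and iodinolysis. Alkyne 21 comes from methyl ester 19 by reduction to the aldehyde and one-carbon homologation. The side chain is thus reduced to a single carboxyl carbon on C1.

**C3–O, then C4–O and C3–I (key disconnection).** Epoxy ester 19 is the methanolysis product of bridged iodolactone 17, and 17 is the iodolactonisation product of cyclohexene acid 16. Direct epoxidation of a C1-substituted cyclohexene would rest on an uncertain balance: the allylic C5 silyloxy group shields one face, and the C6 and C1 substituents shield the other. The lactone tether removes that uncertainty, since oxygen can arrive only on the face of C7. Two stereocentres and the epoxide are removed from the problem. The forward reaction needs only anti addition across C3=C4.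

**C3=C4 and C1–C6.** Acid 16 comes from imide 15 by hydrolysis. Imide 15 comes from diene 14 by ring-closing metathesis, and 14 from aldol adduct 13 by silylation. Adduct 13 is cut at C1–C6 into pentenoyl imide 11 (from acid 8 and auxiliary 9) and α-silyloxy aldehyde 7. The Evans syn-aldol sets C1 and C6 together. It must override the intrinsic facial bias of 7, because the required 5,6-syn relation is the anti-Felkin one.

**C5 from the chiral pool.** Aldehyde 7 comes from bis-silyl ether 6, diol 5 and isopropenyl dioxolane 4. Dioxolane 4 comes from methyl ketone 3 by methylenation, and 3 from glycerate ester 1. The glycerate stereocentre becomes C5 unchanged, its ester carbon becomes C4 and its CH2O carbon becomes C6.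

## Roads not taken

**Alternative 1:** The strategic cut is C3=C4 of an open chain that carries C7 as a protected alcohol. Diene A1 (4-methoxybenzyl ether, bis-triethylsilyl) would close with the second-generation Grubbs catalyst to cyclohexene A2.
- Merits: the ring closure is reliable (the chosen route uses the same metathesis as step 9), and C7 is already at the alcohol level.
- Weak point: it leaves the epoxide face open. A2 would have to be deprotected and epoxidised under direction from a flexible CH2OH arm that sits 1,4 to the olefin, against the steric pull of three other substituents.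
- Comparison: in step count the two roads are level, or Alternative 1 is slightly longer if the 4-methoxybenzyl ether is kept. It avoids an iodide and a strained lactone, which is a real advantage. The chosen plan sets against this a face selectivity that follows from the reach of a tether and not from a balance of effects.

**Alternative 2:** The cut is C1–C6. Zinc or CrCl2 would turn bromide A3 into an allylmetal whose γ-carbon C1 adds to the C6 aldehyde, and the alkoxide would lactonise onto C8 to give the cis-fused α-methylene lactone A4.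
- Merits: ring, exocyclic methylene C14 and the C1/C6 cis relation arise in one step, and the epoxide can be set earlier by a reagent-controlled epoxidation of an open-chain allylic alcohol. In convergence at the ring-forming stage it is better than the chosen plan.
- Weak points:
  - C8 arrives as a lactone carbonyl. Turning it into an (S)-configured acetate-bearing carbon with a prenyl group needs an α-selective prenyl addition, whereas prenyl metals react at the γ-terminus, and the α-methylene lactone also invites conjugate addition.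
  - O6 is locked in the lactone although it must end as an angelate.
  - A3 combines an α-alkoxy aldehyde with a neighbouring epoxide.
  - The C5/C6 relation rests on an open-chain transition state.
- Comparison: the chosen plan forms C8 directly at the right oxidation level under catalyst control, at the price of a longer linear sequence before the ring exists.

**Alternative 3:** The cut is C1–C2. The silyl ketene acetal of vinyl lactone A5 would undergo an Ireland–Claisen ring contraction through a boat transition state to acid A6. A6 is compound 16 with other silyl groups, so the iodolactone step would follow unchanged.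
- Merits: no auxiliary is needed, C1–C2 and C3=C4 form together, and C1 is set by suprafacial transfer.
- Weak points:
  - A5 needs a fully substituted carbinol carbon at C4 with the vinyl group trans to O6. That centre is harder to make than any in the chosen route and is destroyed in the step.
  - Enolisation of a β-silyloxy lactone invites E1cB loss of the C6 silyloxy group.
  - The boat transition state carries two silyloxy groups on the bridge.
- Comparison: it would be the shorter road if A5 were available in a few steps. The chosen plan reaches the same acid from three simple pieces, with every stereocentre set by the chiral pool or a standard aldol.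

Key step: step 11

Assumption: (R)-4-benzyloxazolidin-2-one 9 and all unnumbered reagents are commercial; O5 and O6 are carried as triethylsilyl ethers so that the last deprotection can use buffered fluoride; the antipode of the sulfonamide ligand in step 16 is fixed by one trial with each enantiomer.

## Route

Step 1
Reactants: 1 methyl (S)-2,2-dimethyl-1,3-dioxolane-4-carboxylate
Product: 3 (S)-1-(2,2-dimethyl-1,3-dioxolan-4-yl)ethan-1-one, via Weinreb amide 2 (not isolated)
Conditions: MeNH(OMe)·HCl, iPrMgCl, THF, −20 °C; then MeMgBr, −20 to 0 °C; aq. NH4Cl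
Reagents that add atoms: methylmagnesium bromide, C[Mg]Br (ketone methyl); N,O-dimethylhydroxylamine hydrochloride, CNOC.Cl (amide nitrogen of 2 only, lost again in 3)
Why: The magnesium amide made in the flask converts the ester into Weinreb amide 2, whose chelated adduct with MeMgBr releases the ketone only on work-up (one-pot Weinreb ketone synthesis); the future C5 stereocentre is not touched.

Step 2
Reactants: 3 (S)-1-(2,2-dimethyl-1,3-dioxolan-4-yl)ethan-1-one
Product: 4 (R)-2,2-dimethyl-4-(prop-1-en-2-yl)-1,3-dioxolane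
Conditions: Ph3PCH3Br, KN(SiMe3)2, THF, 0 °C; then 3, −78 °C to rt
Reagents that add atoms: methyltriphenylphosphonium bromide, C[P+](c1ccccc1)(c1ccccc1)c1ccccc1.[Br-]
Why: Wittig methylenation with a slight deficit of base relative to the phosphonium salt leaves no free base to enolise the α-alkoxy ketone; the descriptor changes from S to R only through the priority rules.

Step 3
Reactants: 4 (R)-2,2-dimethyl-4-(prop-1-en-2-yl)-1,3-dioxolane
Product: 5 (R)-3-methylbut-3-ene-1,2-diol
Conditions: Dowex 50W (H+ form), MeOH, rt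
Reagents that add atoms: none
Why: Acid-catalysed transacetalisation to methanol frees the diol without an aqueous work-up, which suits a small water-soluble product that is carried on as a concentrate.

Step 4
Reactants: 5 (R)-3-methylbut-3-ene-1,2-diol
Product: 6 (2R)-3-methyl-1,2-bis(triethylsilyloxy)but-3-ene
Conditions: Et3SiCl, imidazole, DMAP (cat.), CH2Cl2, 0 °C to rt
Reagents that add atoms: chlorotriethylsilane, CC[Si](Cl)(CC)CC
Why: Standard silylation of both hydroxyl groups.

Step 5
Reactants: 6 (2R)-3-methyl-1,2-bis(triethylsilyloxy)but-3-ene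
Product: 7 (2R)-3-methyl-2-(triethylsilyloxy)but-3-enal
Conditions: (COCl)2, DMSO, CH2Cl2, −78 to −40 °C; then iPr2NEt, −78 to −20 °C
Reagents that add atoms: none
Why: Under Swern conditions the primary triethylsilyl ether of a bis-silyl ether is cleaved and oxidised in preference to the secondary one (known selective oxidation of primary triethylsilyl ethers); the aldehyde is used at once because its α-hydrogen is both allylic and next to the carbonyl group.

Step 6
Reactants: 8 pent-4-enoic acid and 9 (R)-4-benzyloxazolidin-2-one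
Product: 11 (R)-4-benzyl-3-(pent-4-enoyl)oxazolidin-2-one, via pent-4-enoic pivalic anhydride 10 (not isolated)
Conditions: tBuCOCl, Et3N, THF, −20 °C; then 9, LiCl, −20 °C to rt
Reagents that add atoms: pivaloyl chloride, CC(C)(C)C(=O)Cl (acyl part of 10 only, none remains in 11)
Why: N-Acylation of the oxazolidinone through the mixed pivalic anhydride with LiCl activation, the standard way of loading this auxiliary.

Step 7
Reactants: 11 (R)-4-benzyl-3-(pent-4-enoyl)oxazolidin-2-one and 7 (2R)-3-methyl-2-(triethylsilyloxy)but-3-enal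
Product: 13 (R)-4-benzyl-3-[(2R,3R,4R)-3-hydroxy-5-methyl-2-(prop-2-en-1-yl)-4-(triethylsilyloxy)hex-5-enoyl]oxazolidin-2-one, via Z dibutylboron enolate 12 (not isolated)
Conditions: Bu2BOTf, iPr2NEt, CH2Cl2, −78 to 0 °C; then 7, −78 to −10 °C; pH 7 buffer, MeOH, H2O2, 0 °C
Reagents that add atoms: dibutylboron triflate, CCCCB(CCCC)OS(=O)(=O)C(F)(F)F (boron of 12 only, none remains in 13)
Why: Evans syn-aldol: the Z boron enolate reacts through a closed chair transition state in which the (R)-benzyl group shields one enolate face, so C1 and C6 are set syn and both R (acyl C2 and C3). The pairing with the (R)-aldehyde asks for the 5,6-syn (anti-Felkin) adduct, so auxiliary control has to override the aldehyde bias.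

Step 8
Reactants: 13 (R)-4-benzyl-3-[(2R,3R,4R)-3-hydroxy-5-methyl-2-(prop-2-en-1-yl)-4-(triethylsilyloxy)hex-5-enoyl]oxazolidin-2-one
Product: 14 (R)-4-benzyl-3-[(2R,3R,4R)-5-methyl-2-(prop-2-en-1-yl)-3,4-bis(triethylsilyloxy)hex-5-enoyl]oxazolidin-2-one
Conditions: Et3SiOTf, 2,6-lutidine, CH2Cl2, −78 to 0 °C
Reagents that add atoms: triethylsilyl trifluoromethanesulfonate, CC[Si](CC)(CC)OS(=O)(=O)C(F)(F)F
Why: A silyl triflate with a hindered base silylates the hydrogen-bonded aldol hydroxyl without retro-aldol cleavage.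

Step 9
Reactants: 14 (R)-4-benzyl-3-[(2R,3R,4R)-5-methyl-2-(prop-2-en-1-yl)-3,4-bis(triethylsilyloxy)hex-5-enoyl]oxazolidin-2-one
Product: 15 (R)-4-benzyl-3-{[(1R,5R,6R)-4-methyl-5,6-bis(triethylsilyloxy)cyclohex-3-en-1-yl]carbonyl}oxazolidin-2-one
Conditions: second-generation Grubbs catalyst (H2IMes)(PCy3)Cl2Ru=CHPh (5 mol %), CH2Cl2 (0.005 M), 40 °C
Reagents that add atoms: none
Why: Ring-closing metathesis starts at the monosubstituted olefin and closes onto the 1,1-disubstituted one with loss of ethylene; trisubstituted cyclohexenes with allylic silyloxy groups are standard products of this catalyst.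

Step 10
Reactants: 15 (R)-4-benzyl-3-{[(1R,5R,6R)-4-methyl-5,6-bis(triethylsilyloxy)cyclohex-3-en-1-yl]carbonyl}oxazolidin-2-one
Product: 16 (1R,5R,6R)-4-methyl-5,6-bis(triethylsilyloxy)cyclohex-3-ene-1-carboxylic acid
Conditions: LiOH, H2O2, THF/H2O, 0 °C; then aq. Na2SO3; 1 M HCl to pH 3, 0 °C
Reagents that add atoms: hydrogen peroxide, OO (as lithium hydroperoxide; one oxygen stays as the carboxyl OH)
Why: Lithium hydroperoxide attacks the exocyclic imide carbonyl selectively and the auxiliary is recovered; these conditions are known not to epimerise α-branched acyl groups.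

Step 11
Reactants: 16 (1R,5R,6R)-4-methyl-5,6-bis(triethylsilyloxy)cyclohex-3-ene-1-carboxylic acid
Product: 17 (1R,4R,5R,6S,7R)-7-iodo-1-methyl-5,6-bis(triethylsilyloxy)-2-oxabicyclo[2.2.2]octan-3-one
Conditions: I2, NaHCO3, MeCN/H2O, 0 °C, dark; aq. Na2S2O3
Reagents that add atoms: iodine, II
Why: Iodine adds reversibly to the C3=C4 olefin of the carboxylate of 16, and only the iodonium ion on the face opposite C7 can be opened, because the axial carboxylate reaches C4 from its own face alone; anti opening forms the C4–O and C3–I bonds of 17. The closest known reaction type is the iodolactonisation of cyclohex-3-ene-1-carboxylic acids under bicarbonate (kinetic) conditions. The one new ring, the δ-lactone of the 2-oxabicyclo[2.2.2]octanone, closes at the tertiary carbon in a 6-exo sense counted through C6–C5 (6-endo counted through C2–C3). The C4 stereocentre is controlled by C1 through the tether (oxygen cis to C7), and the C3 stereocentre follows from the stereospecific anti addition (iodine trans to that oxygen). The step needs face selectivity and Markovnikov regioselectivity: the first is enforced by the reach of the tether, the second by the greater cationic character at the methyl-bearing C4. The reactive half-chair needs only the carboxyl group axial, the C6 and C5 silyloxy groups then being equatorial, so the conformational price is small. Attack at C3 would give the isomeric γ-lactone, which step 12 would convert into the same epoxide.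

Step 12
Reactants: 17 (1R,4R,5R,6S,7R)-7-iodo-1-methyl-5,6-bis(triethylsilyloxy)-2-oxabicyclo[2.2.2]octan-3-one
Product: 19 methyl (1S,2S,3R,4R,6S)-1-methyl-2,3-bis(triethylsilyloxy)-7-oxabicyclo[4.1.0]heptane-4-carboxylate, via iodohydrin methyl ester 18 (not isolated)
Conditions: K2CO3, MeOH, 0 °C to rt
Reagents that add atoms: methanol, CO
Why: Methoxide opens the bridged lactone to ester 18, whose tertiary C4 alkoxide becomes anti-periplanar to the C3–I bond after ring flip and displaces iodide with inversion (intramolecular Williamson closure). The epoxide oxygen therefore stays on the face of C7; this is the known conversion of iodolactones into cis-epoxy esters.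

Step 13
Reactants: 19 methyl (1S,2S,3R,4R,6S)-1-methyl-2,3-bis(triethylsilyloxy)-7-oxabicyclo[4.1.0]heptane-4-carboxylate
Product: 21 (1S,2S,3R,4S,6S)-4-ethynyl-1-methyl-2,3-bis(triethylsilyloxy)-7-oxabicyclo[4.1.0]heptane, via epoxy aldehyde 20 (not isolated)
Conditions: iBu2AlH, CH2Cl2, −78 °C; then MeOH, K2CO3, dimethyl (1-diazo-2-oxopropyl)phosphonate, −78 °C to rt; aq. potassium sodium tartrate
Reagents that add atoms: dimethyl (1-diazo-2-oxopropyl)phosphonate, CC(=O)C(=[N+]=[N-])P(=O)(OC)OC (supplies C14)
Why: Reduction at −78 °C stops at the aluminium hemiacetal, which collapses to aldehyde 20 only when methanol is added; the Ohira–Bestmann reagent then converts it into the alkyne (known one-pot reduction and Seyferth–Gilbert homologation of esters). C1 is exposed to carbonate only briefly at the aldehyde stage.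

Step 14
Reactants: 21 (1S,2S,3R,4S,6S)-4-ethynyl-1-methyl-2,3-bis(triethylsilyloxy)-7-oxabicyclo[4.1.0]heptane
Product: 23 (1S,2S,3R,4R,6S)-4-(1-iodoethenyl)-1-methyl-2,3-bis(triethylsilyloxy)-7-oxabicyclo[4.1.0]heptane, via alkenyl(diisobutyl)alane 22 (not isolated)
Conditions: NiCl2(dppp) (3 mol %), iBu2AlH, THF, 0 °C to rt; then I2, THF, −78 to 0 °C
Reagents that add atoms: iodine, II; diisobutylaluminium hydride, CC(C)C[AlH]CC(C)C (aluminium of 22 only, none remains in 23)
Why: Nickel-catalysed hydroalumination with the bisphosphine dppp places aluminium on the internal carbon of a terminal alkyne (α-selective hydroalumination), and iodinolysis of the C–Al bond gives the 2-iodoalkene. In THF the hydride is consumed by the catalytic cycle faster than it can attack the epoxide.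

Step 15
Reactants: 24 4-methylpent-3-en-1-ol
Product: 25 4-methylpent-3-enal
Conditions: Dess–Martin periodinane, NaHCO3, CH2Cl2, 0 °C
Reagents that add atoms: none
Why: Buffered Dess–Martin oxidation gives the β,γ-unsaturated aldehyde without moving the double bond into conjugation; it is used at once as a cold solution.

Step 16
Reactants: 23 (1S,2S,3R,4R,6S)-4-(1-iodoethenyl)-1-methyl-2,3-bis(triethylsilyloxy)-7-oxabicyclo[4.1.0]heptane and 25 4-methylpent-3-enal
Product: 26 (3S)-6-methyl-2-[(1S,2S,3R,4S,6S)-1-methyl-2,3-bis(triethylsilyloxy)-7-oxabicyclo[4.1.0]heptan-4-yl]hepta-1,5-dien-3-ol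
Conditions: CrCl2, N-[2-(4-isopropyl-4,5-dihydrooxazol-2-yl)-6-methoxyphenyl]methanesulfonamide (one enantiomer), Et3N, THF, rt; then NiCl2 (cat.), 23, 25, rt
Reagents that add atoms: none
Why: Nozaki–Hiyama–Kishi reaction: zerovalent nickel inserts into the C–I bond, transmetalation gives the alkenylchromium species, and its addition to the aldehyde inside the chiral sulfonamide complex sets C8 (asymmetric coupling of 2-iodoalkenes with aldehydes is established). The ligand antipode that gives the (3S) carbinol is used, and the mild organochromium reagent leaves epoxide and silyl ethers alone.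

Step 17
Reactants: 26 (3S)-6-methyl-2-[(1S,2S,3R,4S,6S)-1-methyl-2,3-bis(triethylsilyloxy)-7-oxabicyclo[4.1.0]heptan-4-yl]hepta-1,5-dien-3-ol
Product: 27 (3S)-6-methyl-2-[(1S,2S,3R,4S,6S)-1-methyl-2,3-bis(triethylsilyloxy)-7-oxabicyclo[4.1.0]heptan-4-yl]hepta-1,5-dien-3-yl acetate
Conditions: Ac2O, pyridine, DMAP (cat.), CH2Cl2, 0 °C to rt
Reagents that add atoms: acetic anhydride, CC(=O)OC(C)=O
Why: Standard acetylation of the secondary allylic alcohol; O5 and O6 are still silylated, which distinguishes the acetate site from the angelate sites.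

Step 18
Reactants: 27 (3S)-6-methyl-2-[(1S,2S,3R,4S,6S)-1-methyl-2,3-bis(triethylsilyloxy)-7-oxabicyclo[4.1.0]heptan-4-yl]hepta-1,5-dien-3-yl acetate
Product: 28 (3S)-2-[(1R,2S,3R,4S,6S)-2,3-dihydroxy-1-methyl-7-oxabicyclo[4.1.0]heptan-4-yl]-6-methylhepta-1,5-dien-3-yl acetate
Conditions: HF·pyridine, pyridine, THF, 0 °C to rt
Reagents that add atoms: none
Why: Buffered HF·pyridine removes triethylsilyl ethers at 0 °C; acetate and olefins are inert, and the excess pyridine keeps the medium too weakly acidic to open the epoxide or to move the acetyl group.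

Step 19
Reactants: 28 (3S)-2-[(1R,2S,3R,4S,6S)-2,3-dihydroxy-1-methyl-7-oxabicyclo[4.1.0]heptan-4-yl]-6-methylhepta-1,5-dien-3-yl acetate and 29 angelic acid
Product: 31 (1S,2S,3R,4S,6S)-4-[(3S)-3-acetoxy-6-methylhepta-1,5-dien-2-yl]-1-methyl-7-oxabicyclo[4.1.0]heptane-2,3-diyl bis[(2Z)-2-methylbut-2-enoate], via angelic 2,4,6-trichlorobenzoic anhydride 30 (not isolated)
Conditions: 29, 2,4,6-trichlorobenzoyl chloride, Et3N, toluene, rt; then 28, 80 °C
Reagents that add atoms: 2,4,6-trichlorobenzoyl chloride, O=C(Cl)c1c(Cl)cc(Cl)cc1Cl (aroyl part of 30 only, none remains in 31)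
Why: Yamaguchi-type esterification: the mixed anhydride 30 acylates the alcohols on heating without a nucleophilic catalyst, conditions known to transfer the angeloyl group without Z to E isomerisation. Both secondary hydroxyl groups are acylated to give the target.

## Compound list

1 | methyl (S)-2,2-dimethyl-1,3-dioxolane-4-carboxylate | COC(=O)[C@@H]1COC(C)(C)O1 | starting material
2 | (S)-N-methoxy-N,2,2-trimethyl-1,3-dioxolane-4-carboxamide | CON(C)C(=O)[C@@H]1COC(C)(C)O1 | intermediate (not isolated)
3 | (S)-1-(2,2-dimethyl-1,3-dioxolan-4-yl)ethan-1-one | CC(=O)[C@@H]1COC(C)(C)O1 | intermediate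
4 | (R)-2,2-dimethyl-4-(prop-1-en-2-yl)-1,3-dioxolane | C=C(C)[C@@H]1COC(C)(C)O1 | intermediate
5 | (R)-3-methylbut-3-ene-1,2-diol | C=C(C)[C@@H](O)CO | intermediate
6 | (2R)-3-methyl-1,2-bis(triethylsilyloxy)but-3-ene | C=C(C)[C@@H](O[Si](CC)(CC)CC)CO[Si](CC)(CC)CC | intermediate
7 | (2R)-3-methyl-2-(triethylsilyloxy)but-3-enal | C=C(C)[C@@H](O[Si](CC)(CC)CC)C=O | intermediate
8 | pent-4-enoic acid | C=CCCC(=O)O | starting material
9 | (R)-4-benzyloxazolidin-2-one | O=C1N[C@H](Cc2ccccc2)CO1 | starting material
10 | pent-4-enoic pivalic anhydride | C=CCCC(=O)OC(=O)C(C)(C)C | intermediate (not isolated)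
11 | (R)-4-benzyl-3-(pent-4-enoyl)oxazolidin-2-one | C=CCCC(=O)N1[C@H](Cc2ccccc2)COC1=O | intermediate
12 | Z dibutylboron enolate of 11 | C=CC/C=C(\OB(CCCC)CCCC)N1[C@H](Cc2ccccc2)COC1=O | intermediate (not isolated)
13 | (R)-4-benzyl-3-[(2R,3R,4R)-3-hydroxy-5-methyl-2-(prop-2-en-1-yl)-4-(triethylsilyloxy)hex-5-enoyl]oxazolidin-2-one | C=C(C)[C@@H](O[Si](CC)(CC)CC)[C@H](O)[C@@H](CC=C)C(=O)N1[C@H](Cc2ccccc2)COC1=O | intermediate
14 | (R)-4-benzyl-3-[(2R,3R,4R)-5-methyl-2-(prop-2-en-1-yl)-3,4-bis(triethylsilyloxy)hex-5-enoyl]oxazolidin-2-one | C=C(C)[C@@H](O[Si](CC)(CC)CC)[C@H](O[Si](CC)(CC)CC)[C@@H](CC=C)C(=O)N1[C@H](Cc2ccccc2)COC1=O | intermediate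
15 | (R)-4-benzyl-3-{[(1R,5R,6R)-4-methyl-5,6-bis(triethylsilyloxy)cyclohex-3-en-1-yl]carbonyl}oxazolidin-2-one | O=C([C@@H]1CC=C(C)[C@@H](O[Si](CC)(CC)CC)[C@@H]1O[Si](CC)(CC)CC)N2[C@H](Cc3ccccc3)COC2=O | intermediate
16 | (1R,5R,6R)-4-methyl-5,6-bis(triethylsilyloxy)cyclohex-3-ene-1-carboxylic acid | O=C(O)[C@@H]1CC=C(C)[C@@H](O[Si](CC)(CC)CC)[C@@H]1O[Si](CC)(CC)CC | intermediate
17 | (1R,4R,5R,6S,7R)-7-iodo-1-methyl-5,6-bis(triethylsilyloxy)-2-oxabicyclo[2.2.2]octan-3-one | O=C1O[C@@]2(C)[C@H](I)C[C@@H]1[C@@H](O[Si](CC)(CC)CC)[C@@H]2O[Si](CC)(CC)CC | intermediate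
18 | methyl (1R,2R,3S,4R,5R)-4-hydroxy-5-iodo-4-methyl-2,3-bis(triethylsilyloxy)cyclohexane-1-carboxylate | COC(=O)[C@@H]1C[C@@H](I)[C@](C)(O)[C@@H](O[Si](CC)(CC)CC)[C@@H]1O[Si](CC)(CC)CC | intermediate (not isolated)
19 | methyl (1S,2S,3R,4R,6S)-1-methyl-2,3-bis(triethylsilyloxy)-7-oxabicyclo[4.1.0]heptane-4-carboxylate | COC(=O)[C@@H]1C[C@@H]2O[C@]2(C)[C@@H](O[Si](CC)(CC)CC)[C@@H]1O[Si](CC)(CC)CC | intermediate
20 | (1S,2S,3R,4R,6S)-1-methyl-2,3-bis(triethylsilyloxy)-7-oxabicyclo[4.1.0]heptane-4-carbaldehyde | O=C[C@@H]1C[C@@H]2O[C@]2(C)[C@@H](O[Si](CC)(CC)CC)[C@@H]1O[Si](CC)(CC)CC | intermediate (not isolated)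
21 | (1S,2S,3R,4S,6S)-4-ethynyl-1-methyl-2,3-bis(triethylsilyloxy)-7-oxabicyclo[4.1.0]heptane | C#C[C@@H]1C[C@@H]2O[C@]2(C)[C@@H](O[Si](CC)(CC)CC)[C@@H]1O[Si](CC)(CC)CC | intermediate
22 | diisobutyl{1-[(1S,2S,3R,4R,6S)-1-methyl-2,3-bis(triethylsilyloxy)-7-oxabicyclo[4.1.0]heptan-4-yl]ethenyl}alumane | C=C([Al](CC(C)C)CC(C)C)[C@@H]1C[C@@H]2O[C@]2(C)[C@@H](O[Si](CC)(CC)CC)[C@@H]1O[Si](CC)(CC)CC | intermediate (not isolated)
23 | (1S,2S,3R,4R,6S)-4-(1-iodoethenyl)-1-methyl-2,3-bis(triethylsilyloxy)-7-oxabicyclo[4.1.0]heptane | C=C(I)[C@@H]1C[C@@H]2O[C@]2(C)[C@@H](O[Si](CC)(CC)CC)[C@@H]1O[Si](CC)(CC)CC | intermediate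
24 | 4-methylpent-3-en-1-ol | CC(C)=CCCO | starting material
25 | 4-methylpent-3-enal | CC(C)=CCC=O | intermediate
26 | (3S)-6-methyl-2-[(1S,2S,3R,4S,6S)-1-methyl-2,3-bis(triethylsilyloxy)-7-oxabicyclo[4.1.0]heptan-4-yl]hepta-1,5-dien-3-ol | C=C([C@H](CC=C(C)C)O)[C@@H]1C[C@@H]2O[C@]2(C)[C@@H](O[Si](CC)(CC)CC)[C@@H]1O[Si](CC)(CC)CC | intermediate
27 | (3S)-6-methyl-2-[(1S,2S,3R,4S,6S)-1-methyl-2,3-bis(triethylsilyloxy)-7-oxabicyclo[4.1.0]heptan-4-yl]hepta-1,5-dien-3-yl acetate | C=C([C@H](CC=C(C)C)OC(C)=O)[C@@H]1C[C@@H]2O[C@]2(C)[C@@H](O[Si](CC)(CC)CC)[C@@H]1O[Si](CC)(CC)CC | intermediate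
28 | (3S)-2-[(1R,2S,3R,4S,6S)-2,3-dihydroxy-1-methyl-7-oxabicyclo[4.1.0]heptan-4-yl]-6-methylhepta-1,5-dien-3-yl acetate | C=C([C@H](CC=C(C)C)OC(C)=O)[C@@H]1C[C@@H]2O[C@]2(C)[C@@H](O)[C@@H]1O | intermediate
29 | angelic acid, (2Z)-2-methylbut-2-enoic acid | C/C=C(/C)C(=O)O | starting material
30 | angelic 2,4,6-trichlorobenzoic anhydride | C/C=C(/C)C(=O)OC(=O)c1c(Cl)cc(Cl)cc1Cl | intermediate (not isolated)
31 | (1S,2S,3R,4S,6S)-4-[(3S)-3-acetoxy-6-methylhepta-1,5-dien-2-yl]-1-methyl-7-oxabicyclo[4.1.0]heptane-2,3-diyl bis[(2Z)-2-methylbut-2-enoate] (CNP0188566.1) | C=C([C@H](CC=C(C)C)OC(C)=O)[C@@H]1C[C@@H]2O[C@]2(C)[C@@H](OC(=O)/C(C)=C\C)[C@@H]1OC(=O)/C(C)=C\C | target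

## Step count and least certain steps

Total step count: 19. Longest linear sequence: 17 steps (steps 1–5, 7–14 and 16–19); steps 6 and 15 are one-step side branches.

**Step 11 (key step).** The lactone may close slowly because the boat places the C6 silyloxy group beside the lactone bridge. Participation of the O6 silyl ether in opening the iodonium ion (iodoetherification with loss of the silyl group) could compete. Fallback from 16: reduction with LiAlH4 (THF, 0 °C) gives [(1S,5R,6R)-4-methyl-5,6-bis(triethylsilyloxy)cyclohex-3-en-1-yl]methanol F1. Hydroxyl-directed epoxidation with VO(acac)2 and tBuOOH delivers oxygen to the face of the carbinol arm and gives [(1S,2S,3R,4S,6S)-1-methyl-2,3-bis(triethylsilyloxy)-7-oxabicyclo[4.1.0]heptan-4-yl]methanol F2. Dess–Martin oxidation returns to the route at aldehyde 20, which is homologated to 21 with the Ohira–Bestmann reagent as in the second half of step 13.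

**Step 7.** Facial selectivity may erode because the auxiliary and the α-silyloxy aldehyde are a mismatched pair. The aldehyde may also epimerise or slip into conjugation before it reacts. Fallback from 11 (through enolate 12): aldol addition to achiral 3-methylbut-2-enal gives (R)-4-benzyl-3-[(2R,3S)-3-hydroxy-5-methyl-2-(prop-2-en-1-yl)hex-4-enoyl]oxazolidin-2-one F3. A hydroxyl-directed Schenck ene reaction with singlet oxygen (O2, tetraphenylporphyrin, light, CH2Cl2) gives the threo product (R)-4-benzyl-3-[(2R,3R,4R)-4-hydroperoxy-3-hydroxy-5-methyl-2-(prop-2-en-1-yl)hex-5-enoyl]oxazolidin-2-one F4. PPh3 reduces it to (R)-4-benzyl-3-[(2R,3R,4R)-3,4-dihydroxy-5-methyl-2-(prop-2-en-1-yl)hex-5-enoyl]oxazolidin-2-one F5. Double silylation (Et3SiOTf, 2,6-lutidine) returns to the route at 14. The chiral aldehyde 7 and steps 1–5 are then not needed.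

**Step 13.** Over-reduction of the ester may occur. Epimerisation at C1, or β-elimination of the C6 silyloxy group, is possible while the aldehyde sits in basic methanol. Fallback from 19: MeNH(OMe)·HCl and iPrMgCl give (1S,2S,3R,4R,6S)-N-methoxy-N,1-dimethyl-2,3-bis(triethylsilyloxy)-7-oxabicyclo[4.1.0]heptane-4-carboxamide F6. MeLi at −78 °C gives 1-[(1S,2S,3R,4R,6S)-1-methyl-2,3-bis(triethylsilyloxy)-7-oxabicyclo[4.1.0]heptan-4-yl]ethan-1-one F7. Kinetic enolisation at the methyl group with KN(SiMe3)2 and trapping with PhNTf2 gives 1-[(1S,2S,3R,4R,6S)-1-methyl-2,3-bis(triethylsilyloxy)-7-oxabicyclo[4.1.0]heptan-4-yl]ethenyl trifluoromethanesulfonate F8. F8 couples with 25 under the chromium and nickel conditions of step 16 and returns to the route at 26.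

**Step 14.** The epoxide may be opened reductively by iBu2AlH, or α-selectivity may be lost with an alkyne that is branched at the propargylic carbon. Fallback from 21: Markovnikov hydrosilylation with Et3SiH catalysed by [Cp*Ru(MeCN)3]PF6 gives triethyl{1-[(1S,2S,3R,4R,6S)-1-methyl-2,3-bis(triethylsilyloxy)-7-oxabicyclo[4.1.0]heptan-4-yl]ethenyl}silane F9. Iododesilylation with N-iodosuccinimide in MeCN returns to the route at 23.

**Step 16.** Ligand control at C8 may be weak because the alkenyl iodide is hindered next to the reacting carbon. Aldehyde 25 may isomerise to the conjugated enal. Fallback from 23: the same coupling without chiral ligand gives the C8-epimeric mixture (3RS)-6-methyl-2-[(1S,2S,3R,4S,6S)-1-methyl-2,3-bis(triethylsilyloxy)-7-oxabicyclo[4.1.0]heptan-4-yl]hepta-1,5-dien-3-ol F10. Dess–Martin oxidation gives 6-methyl-2-[(1S,2S,3R,4S,6S)-1-methyl-2,3-bis(triethylsilyloxy)-7-oxabicyclo[4.1.0]heptan-4-yl]hepta-1,5-dien-3-one F11. Corey–Bakshi–Shibata reduction with the (R)-oxazaborolidine and BH3·SMe2, in which the 1,1-disubstituted alkenyl group acts as the larger substituent, returns to the route at 26.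

**Step 19.** Acylation of the hindered C5 hydroxyl next to the fully substituted epoxide carbon may be incomplete. Z to E isomerisation of the angeloyl group may set in on long heating. Fallback from 28: esterification of both hydroxyl groups with 2-[bis(2,2,2-trifluoroethoxy)phosphoryl]propanoic acid (EDC·HCl, DMAP) gives (1S,2S,3R,4S,6S)-4-[(3S)-3-acetoxy-6-methylhepta-1,5-dien-2-yl]-1-methyl-7-oxabicyclo[4.1.0]heptane-2,3-diyl bis{2-[bis(2,2,2-trifluoroethoxy)phosphoryl]propanoate} F12. A double Still–Gennari olefination with acetaldehyde (KN(SiMe3)2, 18-crown-6, THF, −78 °C) builds both Z-trisubstituted enoates on the ring and returns to the route at 31.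

## Further compounds

F1 | step 11 | [(1S,5R,6R)-4-methyl-5,6-bis(triethylsilyloxy)cyclohex-3-en-1-yl]methanol | OC[C@@H]1CC=C(C)[C@@H](O[Si](CC)(CC)CC)[C@@H]1O[Si](CC)(CC)CC
F2 | step 11 | [(1S,2S,3R,4S,6S)-1-methyl-2,3-bis(triethylsilyloxy)-7-oxabicyclo[4.1.0]heptan-4-yl]methanol | OC[C@@H]1C[C@@H]2O[C@]2(C)[C@@H](O[Si](CC)(CC)CC)[C@@H]1O[Si](CC)(CC)CC
F3 | step 7 | (R)-4-benzyl-3-[(2R,3S)-3-hydroxy-5-methyl-2-(prop-2-en-1-yl)hex-4-enoyl]oxazolidin-2-one | CC(C)=C[C@H](O)[C@@H](CC=C)C(=O)N1[C@H](Cc2ccccc2)COC1=O
F4 | step 7 | (R)-4-benzyl-3-[(2R,3R,4R)-4-hydroperoxy-3-hydroxy-5-methyl-2-(prop-2-en-1-yl)hex-5-enoyl]oxazolidin-2-one | C=C(C)[C@@H](OO)[C@H](O)[C@@H](CC=C)C(=O)N1[C@H](Cc2ccccc2)COC1=O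
F5 | step 7 | (R)-4-benzyl-3-[(2R,3R,4R)-3,4-dihydroxy-5-methyl-2-(prop-2-en-1-yl)hex-5-enoyl]oxazolidin-2-one | C=C(C)[C@@H](O)[C@H](O)[C@@H](CC=C)C(=O)N1[C@H](Cc2ccccc2)COC1=O
F6 | step 13 | (1S,2S,3R,4R,6S)-N-methoxy-N,1-dimethyl-2,3-bis(triethylsilyloxy)-7-oxabicyclo[4.1.0]heptane-4-carboxamide | CON(C)C(=O)[C@@H]1C[C@@H]2O[C@]2(C)[C@@H](O[Si](CC)(CC)CC)[C@@H]1O[Si](CC)(CC)CC
F7 | step 13 | 1-[(1S,2S,3R,4R,6S)-1-methyl-2,3-bis(triethylsilyloxy)-7-oxabicyclo[4.1.0]heptan-4-yl]ethan-1-one | CC(=O)[C@@H]1C[C@@H]2O[C@]2(C)[C@@H](O[Si](CC)(CC)CC)[C@@H]1O[Si](CC)(CC)CC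
F8 | step 13 | 1-[(1S,2S,3R,4R,6S)-1-methyl-2,3-bis(triethylsilyloxy)-7-oxabicyclo[4.1.0]heptan-4-yl]ethenyl trifluoromethanesulfonate | C=C(OS(=O)(=O)C(F)(F)F)[C@@H]1C[C@@H]2O[C@]2(C)[C@@H](O[Si](CC)(CC)CC)[C@@H]1O[Si](CC)(CC)CC
F9 | step 14 | triethyl{1-[(1S,2S,3R,4R,6S)-1-methyl-2,3-bis(triethylsilyloxy)-7-oxabicyclo[4.1.0]heptan-4-yl]ethenyl}silane | C=C([Si](CC)(CC)CC)[C@@H]1C[C@@H]2O[C@]2(C)[C@@H](O[Si](CC)(CC)CC)[C@@H]1O[Si](CC)(CC)CC
F10 | step 16 | (3RS)-6-methyl-2-[(1S,2S,3R,4S,6S)-1-methyl-2,3-bis(triethylsilyloxy)-7-oxabicyclo[4.1.0]heptan-4-yl]hepta-1,5-dien-3-ol | C=C(C(O)CC=C(C)C)[C@@H]1C[C@@H]2O[C@]2(C)[C@@H](O[Si](CC)(CC)CC)[C@@H]1O[Si](CC)(CC)CC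
F11 | step 16 | 6-methyl-2-[(1S,2S,3R,4S,6S)-1-methyl-2,3-bis(triethylsilyloxy)-7-oxabicyclo[4.1.0]heptan-4-yl]hepta-1,5-dien-3-one | C=C(C(=O)CC=C(C)C)[C@@H]1C[C@@H]2O[C@]2(C)[C@@H](O[Si](CC)(CC)CC)[C@@H]1O[Si](CC)(CC)CC
F12 | step 19 | (1S,2S,3R,4S,6S)-4-[(3S)-3-acetoxy-6-methylhepta-1,5-dien-2-yl]-1-methyl-7-oxabicyclo[4.1.0]heptane-2,3-diyl bis{2-[bis(2,2,2-trifluoroethoxy)phosphoryl]propanoate} | C=C([C@H](CC=C(C)C)OC(C)=O)[C@@H]1C[C@@H]2O[C@]2(C)[C@@H](OC(=O)C(C)P(=O)(OCC(F)(F)F)OCC(F)(F)F)[C@@H]1OC(=O)C(C)P(=O)(OCC(F)(F)F)OCC(F)(F)F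
A1 | alternative 1 | 4-methoxybenzyl ether of (2S,3R,4R)-5-methyl-2-(prop-2-en-1-yl)-3,4-bis(triethylsilyloxy)hex-5-en-1-ol | C=CC[C@@H](COCc1ccc(OC)cc1)[C@@H](O[Si](CC)(CC)CC)[C@H](O[Si](CC)(CC)CC)C(C)=C
A2 | alternative 1 | 4-methoxybenzyl ether of [(1S,5R,6R)-4-methyl-5,6-bis(triethylsilyloxy)cyclohex-3-en-1-yl]methanol | COc1ccc(COC[C@@H]2CC=C(C)[C@@H](O[Si](CC)(CC)CC)[C@@H]2O[Si](CC)(CC)CC)cc1
A3 | alternative 2 | methyl (2Z)-2-(bromomethyl)-4-[(2S,3S)-3-{(1R)-1-[(4-methoxybenzyl)oxy]-2-oxoethyl}-3-methyloxiran-2-yl]but-2-enoate | COC(=O)/C(CBr)=C/C[C@@H]1O[C@]1(C)[C@@H](OCc2ccc(OC)cc2)C=O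
A4 | alternative 2 | cis-fused epoxy α-methylene-γ-butyrolactone carrying the C5 4-methoxybenzyl ether | C=C1C(=O)O[C@@H]2[C@H]1C[C@@H]3O[C@]3(C)[C@H]2OCc4ccc(OC)cc4
A5 | alternative 3 | 4,5-bis(tert-butyldimethylsilyloxy)-6-ethenyl-6-methyloxan-2-one (ethenyl trans to the C4 silyloxy group, cis to the C5 silyloxy group) | C=C[C@]1(C)OC(=O)C[C@@H](O[Si](C)(C)C(C)(C)C)[C@@H]1O[Si](C)(C)C(C)(C)C
A6 | alternative 3 | (1R,5R,6R)-5,6-bis(tert-butyldimethylsilyloxy)-4-methylcyclohex-3-ene-1-carboxylic acid | OC(=O)[C@@H]1CC=C(C)[C@@H](O[Si](C)(C)C(C)(C)C)[C@@H]1O[Si](C)(C)C(C)(C)C
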